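(The runs come from a simulation from invented constants; the scatter is artificial.)

The pitfall is to call free X unreadable because no reading shows X. The rate of D shows it.

| flask | Z | X | remark | time |
|---|---|---|---|---|
| delta | 0.050 M (fed, over 30 h) | 0.075 M | the very flask that is asked about, followed so far |  |
| eta | 0.075 M (fed, over 30 h) | 0.075 M | run made earlier |  |
| flask | 0.050 M (fed, over 30 h) | 0.0750 M |  | 6.0 d |

- delta (time / h: Z / %, D / %): 8.00: 16.3, 9.8; 15.0: 28.9, 20.1; 20.0: 37.9, 28.9; 30.0: 60.6, 37.5; 40.0: 57.5, 43.1
- eta (time / d: Z / %, D / %): 0.417: 21.1, 11.7; 0.833: 40.5, 25.2; 1.25: 69.3, 31.1; 1.67: 66.5, 33.5; 2.08: 64.3, 36.0; 2.50: 63.2, 36.8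

(each reading ± 0.5 percentage points)

1. part of the Z that has reacted at 6.0 d
2. share of the unused X that is free and not bound as G, at 6.0 d

The share asked is free X over free plus bound X. Which number must I know well? I take bound X as near D, at one X per D, but that is a guess, since the runs do not show how much X is bound, and an error there passes into the share. Free X could lie far below its charge, and the share follows it directly. Free X leaves a trace in the rate of D, so I read it first.

D forms from Z and X, so the rate of D per Z, a pseudo-first-order constant, should follow free X. Over the first 8.00 h of the delta run it is 0.150 h⁻¹, with X taken as still near its charge. Dividing by 0.075 M gives my meter, the rate per Z and per unit of free X: 2.00 M⁻¹ h⁻¹.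

The eta run has the same X charge. From 1.67 d to 2.50 d its D rises 3.3 percentage points, against a scatter of 0.5 points, so its rate per Z is 0.00255 h⁻¹. That reads as free X of 0.00127 M. Its D is then 0.0276 M. Holding that rate from 40.0 h on gives this flask 58.4% reacted, a high figure since Z falls. With bound X guessed equal to the eta D, my share is 4.41%, no firmer than that guess.

The forecast gives 54% and 45%, on the ground that “the product itself shuts the reaction down”.

The flask gives 54.1% and 3.52%.

    Z + X → J + D (k = 2.30 M⁻¹ h⁻¹)
    X + J ⇌ G, settled at all times (K = 2100 M⁻¹)
    2 X → E (k = 0.450 M⁻¹ h⁻¹)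

This flask holds X at 0.683% of its charge, or 5.13 × 10⁻⁴ M, less than my 0.00127 M, beside G at 0.0140 M. At 2.00 M⁻¹ h⁻¹ that free X means 0.00103 h⁻¹ per Z. A neighbour flask with 0.020 M of Z keeps X at 2.33%. The same meter gives it 0.00350 h⁻¹, faster than this flask. Beside its G of 0.0130 M, the free share comes to 11.8%, and its D stands at 82.8%.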